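The reading at 1.50 min gives the most G of either earlier run, so I look for the top of the new flask near that time.

| flask | Q | remark | time |
|---|---|---|---|
| west | 13 mM | run made earlier |  |
| north-east | 30 mM | run made earlier |  |
| flask | 20 mM |  | 40 min |

| run | time / min | G / % | Q / % |
|---|---|---|---|
| west | 0.500 | 25.9 | 56.6 |
| west | 1.50 | 44.3 | 18.4 |
| west | 5.00 | 32.7 | 0 |
| west | 15.0 | 7.0 | 0.3 |
| west | 50.0 | 0 | 0 |
| north-east | 0.500 | 24.9 | 55.3 |
| north-east | 1.50 | 45.0 | 18.1 |
| north-east | 5.00 | 33.1 | 0.1 |
| north-east | 15.0 | 7.2 | 0.1 |
| north-east | 50.0 | 0 | 0 |

(standard deviation of a reading: 0.5 percentage points)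

1. when, up to 40 min, the flask holds most G
2. the amount of G, in percent of the Q charged, at that time

The first setting is the charge. By hand, first-order steps leave percentages untouched by the charge, and the two runs, at 13 mM and 30 mM of Q, differ at that reading by 0.7 percentage points, about what a scatter of 0.5 points gives between two readings. So I take their mean as one curve for 20 mM.

The second setting is the time. On the mean curve Q falls at 1.12 /min and G's tail falls at 0.153 /min, more slowly. For a chain with these two rates, the maximum comes at the logarithm of their ratio over their difference, 2.06 min, far inside the 40 min allowed.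

Carrying the tail back from 5.00 min gives the share of Q that goes to G, the selectivity: 61.1%. At the maximum, G is this share times the exponential of minus G's rate times the peak time. I call that the peak share 44.6%, the part of the charge standing as G at its top. As a check on replacing the curves by single rates, the chain gives 43.1% at 1.50 min, which is 1.6 points below the mean reading. So I commit to a top between 44.6% and 46.2%.

The forecast says 2.05 min and 45.3%, a height above my peak share, holding that “about 62% of Q goes to G”.

The flask holds most G at 2.02 min, 45.7% of its charge, inside my band. The top is flat: it holds 44.9% at 1.61 min and 44.8% at 2.52 min.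

    Q ⇌ Z (K = 2.40, k = 0.00750 /s)
    Q → G (k = 0.0120 /s)
    Z → X (k = 0.0350 /s)
    G → J (k = 0.00240 /s)
    Z ⇌ D (K = 11.0, k = 0.00340 /s)
    G ⇌ L (K = 25.0, k = 2.90 × 10⁻⁴ /s)

For the neighbour flask, charged with 12 mM of Q, the peak share gives 5.35 mM of G, and that flask reaches 45.7% of its charge, 5.48 mM.

The readings come from a simulation with made-up constants; scatter was added.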